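## Retrosynthetic overview

1. Target 21 comes from diepoxy alcohol 18 by a late angeloylation that keeps the Z geometry. 18 comes from (E,E)-germacra-1(10),4-diene 17, where both oxirane rings (C1–C10 and C4–C5) are made in one operation and the ring conformation sets C1, C10, C4 and C5.
2. 17 comes from the ten-membered carbocycle 14 by hydrogenation of the isopropenyl group, Mitsunobu inversion with acetic acid at C6 and desilylation at C2.
3. Key disconnection, C6–C7 of the ten-membered carbocycle: C6 (the acetoxy carbon) and C7 (the ring carbon carrying the isopropyl group C11–C13) are neighbours. With C11=C12 unsaturated, this 1-hydroxy-2-isopropenyl unit is the retron of an aldehyde allylation (C6 = aldehyde carbon, C7 = γ-carbon of the allyl unit C12–C11=C7), which opens the ring to the acyclic chloro-enal 12; the E-alkenes C4=C5 and C1=C10 (the later oxiranes) stiffen the chain.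
4. 12 comes from 8-chlorogeranial 5 and silyl dienol ether 8 by a catalytic asymmetric vinylogous Mukaiyama aldol reaction, which sets C2; 5 comes from geranyl acetate 1.
5. Ring order: ten-membered carbocycle first (step 10), then the two oxirane rings together (step 14).

Key step: step 10

Remark on numbering: open-chain compounds carry IUPAC locants. From step 10 on, germacrane numbers are used (ring C1–C10, C14 on C10, C15 on C4, C11–C13 on C7; in 12 the aldehyde carbon is C6, the CH2Cl carbon C12 and the silyloxy carbon C2). α/β refer to the usual germacrane drawing with the C7 side chain β.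

Assumption: the two chiral catalysts are used as the antipodes that give Re-face addition in step 6 and Si-face addition in step 10; which antipode that is has to be fixed on a model aldehyde.

## Route

Step 1
Reactants: 1 geranyl acetate
Product: 2 (2E,6E)-8-hydroxy-3,7-dimethylocta-2,6-dien-1-yl acetate
Conditions: SeO2 (cat.), tBuOOH, salicylic acid (cat.), CH2Cl2, rt
Reagents that add atoms: tert-butyl hydroperoxide, CC(C)(C)OO (oxygen passed on through catalytic SeO2)
Why: SeO2-catalysed allylic oxidation (ene reaction followed by a [2,3]-sigmatropic shift) should hydroxylate the E-methyl group of the electron-rich terminal alkene, the inner alkene being deactivated by the allylic acetate, and the [2,3] shift fixes the E geometry.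

Step 2
Reactants: 2 (2E,6E)-8-hydroxy-3,7-dimethylocta-2,6-dien-1-yl acetate
Product: 3 (2E,6E)-8-chloro-3,7-dimethylocta-2,6-dien-1-yl acetate
Conditions: PPh3, CCl4, reflux
Reagents that add atoms: carbon tetrachloride, ClC(Cl)(Cl)Cl
Why: Appel chlorination should displace the alkoxyphosphonium group by chloride in an SN2 step at the primary allylic carbon, without allylic transposition and with retention of the alkene geometry.

Step 3
Reactants: 3 (2E,6E)-8-chloro-3,7-dimethylocta-2,6-dien-1-yl acetate
Product: 4 (2E,6E)-8-chloro-3,7-dimethylocta-2,6-dien-1-ol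
Conditions: iBu2AlH, CH2Cl2, −78 °C; aq. potassium sodium tartrate
Reagents that add atoms: none
Why: Reductive cleavage of the acetate by the aluminium hydride at low temperature should free the alcohol under non-nucleophilic conditions that leave the primary allylic chloride untouched.

Step 4
Reactants: 4 (2E,6E)-8-chloro-3,7-dimethylocta-2,6-dien-1-ol
Product: 5 (2E,6E)-8-chloro-3,7-dimethylocta-2,6-dienal
Conditions: MnO2, CH2Cl2, rt
Reagents that add atoms: none
Why: MnO2 oxidises allylic alcohols selectively to enals without E/Z isomerisation and does not touch the allylic chloride.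

Step 5
Reactants: 6 ethyl 3-methylbut-2-enoate
Product: 8 tert-butyl[(1-ethoxy-3-methylbuta-1,3-dien-1-yl)oxy]dimethylsilane, via lithium dienolate 7 (not isolated)
Conditions: LiN(iPr)2, THF, −78 °C; tBuMe2SiCl, DMPU, −78 °C to rt
Reagents that add atoms: tert-butyldimethylsilyl chloride, CC(C)(C)[Si](C)(C)Cl
Why: γ-Deprotonation of the unsaturated ester gives the extended dienolate, which the silyl chloride traps on oxygen (standard silyl dienol ether formation).

Step 6
Reactants: 5 (2E,6E)-8-chloro-3,7-dimethylocta-2,6-dienal; 8 tert-butyl[(1-ethoxy-3-methylbuta-1,3-dien-1-yl)oxy]dimethylsilane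
Product: 9 ethyl (2E,5R,6E,10E)-12-chloro-5-hydroxy-3,7,11-trimethyldodeca-2,6,10-trienoate
Conditions: SiCl4, chiral binaphthyldiamine-derived bisphosphoramide (5 mol %), iPr2NEt (cat.), CH2Cl2, −78 °C; aq. NaHCO3
Reagents that add atoms: none
Why: In this vinylogous Mukaiyama aldol reaction under Lewis-base-activated SiCl4 catalysis the dienol ether should attack through its γ-carbon, the s-trans diene gives the E-trisubstituted enoate, and the chiral phosphoramide-bound silicon cation directs addition to the Re face of the enal, which sets C5 as R (C2 of the target).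

Step 7
Reactants: 9 ethyl (2E,5R,6E,10E)-12-chloro-5-hydroxy-3,7,11-trimethyldodeca-2,6,10-trienoate
Product: 10 ethyl (2E,5R,6E,10E)-5-[(tert-butyldimethylsilyl)oxy]-12-chloro-3,7,11-trimethyldodeca-2,6,10-trienoate
Conditions: tBuMe2SiCl, imidazole, DMF, rt
Reagents that add atoms: tert-butyldimethylsilyl chloride, CC(C)(C)[Si](C)(C)Cl
Why: Imidazole-promoted silylation protects the secondary allylic alcohol as an ether that survives hydride, chromium and Mitsunobu conditions and does not affect the stereocentre.

Step 8
Reactants: 10 ethyl (2E,5R,6E,10E)-5-[(tert-butyldimethylsilyl)oxy]-12-chloro-3,7,11-trimethyldodeca-2,6,10-trienoate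
Product: 11 (2E,5R,6E,10E)-5-[(tert-butyldimethylsilyl)oxy]-12-chloro-3,7,11-trimethyldodeca-2,6,10-trien-1-ol
Conditions: iBu2AlH, CH2Cl2, −78 °C; aq. potassium sodium tartrate
Reagents that add atoms: none
Why: 1,2-Reduction of the conjugated ester by the aluminium hydride at −78 °C should give the E-allylic alcohol while the allylic chloride and the silyl ether remain.

Step 9
Reactants: 11 (2E,5R,6E,10E)-5-[(tert-butyldimethylsilyl)oxy]-12-chloro-3,7,11-trimethyldodeca-2,6,10-trien-1-ol
Product: 12 (2E,5R,6E,10E)-5-[(tert-butyldimethylsilyl)oxy]-12-chloro-3,7,11-trimethyldodeca-2,6,10-trienal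
Conditions: MnO2, CH2Cl2, rt
Reagents that add atoms: none
Why: Neutral MnO2 oxidation of the allylic alcohol should give the E-enal without base that could eliminate the γ-silyloxy group.

Step 10
Reactants: 12 (2E,5R,6E,10E)-5-[(tert-butyldimethylsilyl)oxy]-12-chloro-3,7,11-trimethyldodeca-2,6,10-trienal
Product: 14 (1(10)E,4E,2R,6R,7S)-2-[(tert-butyldimethylsilyl)oxy]germacra-1(10),4,11-trien-6-ol, via trimethylsilyl ether 13 (not isolated)
Conditions: CrCl2 (15 mol %), chiral 1,8-bis(4-isopropyloxazolin-2-yl)carbazole ligand (18 mol %), Mn powder, Me3SiCl, iPr2NEt, THF, syringe-pump addition of 12 (final 3 mM), rt; then K2CO3 (cat.), MeOH, 0 °C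
Reagents that add atoms: none
Why: Catalytic Nozaki–Hiyama–Kishi allylation: divalent chromium (kept reduced by Mn) inserts into the primary allylic C12–Cl bond, and the resulting allylchromium (trivalent chromium bound at C12) adds through its γ-carbon C7 to the aldehyde carbon C6 in a chair-like six-membered transition state, after which Me3SiCl frees the catalyst by silylating the alkoxide to 13. The closest known reaction type is the chromium-mediated allyl halide–aldehyde coupling that closes ten-membered germacrane carbocycles at this same C6–C7 bond from 12-halofarnesal chains, combined here with ligand-controlled asymmetric chromium crotyl-type additions. The single ring formed, the ten-membered carbocycle, closes by 10-exo-trig attack on the carbonyl with allylic transposition, which leaves C11=C12 as the exocyclic isopropenyl group. C6 and C7 are created together: their relative configuration (6α-OH, 7β-isopropenyl, anti in the crotylation sense) follows from the E-allylchromium (C8 trans to CH2Cr) placing C5 and C8 equatorial on the chair, and the absolute sense (Si-face attack at C6, giving 6R,7S) is assigned to the chiral tridentate ligand, because the remote C2 stereocentre only orients the C1=C10 plane (H-2 eclipsing C14) and the crossed and parallel dispositions of the two alkene planes should differ little in energy. The step needs γ- over α-attack (the closed transition state delivers only the γ-carbon, so no twelve-membered ring), 1,2- over 1,4-addition to the enal (inherent to allylchromium reagents), ring closure over chain-to-chain coupling (slow addition to millimolar concentration, chain stiffened by the two E-trisubstituted alkenes) and survival of the allylic silyl ether (chromium inserts only into the C–Cl bond).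

Step 11
Reactants: 14 (1(10)E,4E,2R,6R,7S)-2-[(tert-butyldimethylsilyl)oxy]germacra-1(10),4,11-trien-6-ol
Product: 15 (1(10)E,4E,2R,6S,7S)-2-[(tert-butyldimethylsilyl)oxy]germacra-1(10),4-dien-6-ol
Conditions: H2 (1 atm), RhCl(PPh3)3 (5 mol %), benzene, rt
Reagents that add atoms: none
Why: Homogeneous hydrogenation with RhCl(PPh3)3 reduces the unhindered 1,1-disubstituted isopropenyl alkene much faster than the two trisubstituted ring alkenes, so only C11=C12 should be saturated and no stereocentre is affected (the descriptor at C6 changes only through the priority rules).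

Step 12
Reactants: 15 (1(10)E,4E,2R,6S,7S)-2-[(tert-butyldimethylsilyl)oxy]germacra-1(10),4-dien-6-ol
Product: 16 (1(10)E,4E,2R,6R,7S)-2-[(tert-butyldimethylsilyl)oxy]germacra-1(10),4-dien-6-yl acetate
Conditions: PPh3, iPrO2CN=NCO2iPr, AcOH, toluene, 0 °C to rt
Reagents that add atoms: acetic acid, CC(=O)O
Why: In the Mitsunobu reaction the alkoxyphosphonium formed at the allylic C6 hydroxyl is displaced by acetate in an SN2 step, so the acetate enters with inversion (6α-OH to 6β-OAc, 6R), which corrects C6 to the configuration of the target while C2 and C7 stay untouched.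

Step 13
Reactants: 16 (1(10)E,4E,2R,6R,7S)-2-[(tert-butyldimethylsilyl)oxy]germacra-1(10),4-dien-6-yl acetate
Product: 17 (1(10)E,4E,2R,6R,7S)-2-hydroxygermacra-1(10),4-dien-6-yl acetate
Conditions: Bu4NF, AcOH, THF, 0 °C to rt
Reagents that add atoms: none
Why: Fluoride-mediated desilylation buffered with acetic acid should cleave the Si–O bond without base-induced loss of the C6 acetate and without acid that could trigger transannular cyclisation of the diene.

Step 14
Reactants: 17 (1(10)E,4E,2R,6R,7S)-2-hydroxygermacra-1(10),4-dien-6-yl acetate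
Product: 18 (1S,2R,4S,5S,6R,7S,10S)-1,10:4,5-diepoxy-2-hydroxygermacran-6-yl acetate
Conditions: 3-chloroperbenzoic acid (2.3 equiv), NaHCO3, CH2Cl2, 0 °C
Reagents that add atoms: 3-chloroperbenzoic acid, O=C(OO)c1cccc(Cl)c1
Why: In this Prilezhaev epoxidation A(1,3) strain keeps H-2 and H-6 in the planes of the C1=C10 and C4=C5 bonds (eclipsing C14 and C15), so both oxygen substituents lie on the outer faces of the crossed diene, and the peracid, hydrogen-bonded to the C2 hydroxyl at one alkene and confined to the exposed face at the other (the inner faces are shielded across the ring), should add syn to each allylic oxygen and give the threo-epoxy arrangements (1S,10S) and (4S,5S), as peracids are known to attack (E,E)-germacra-1(10),4-dienes from their outer faces.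

Step 15
Reactants: 18 (1S,2R,4S,5S,6R,7S,10S)-1,10:4,5-diepoxy-2-hydroxygermacran-6-yl acetate; 19 angelic acid
Product: 21 (1S,2R,4S,5S,6R,7S,10S)-6-acetoxy-1,10:4,5-diepoxygermacran-2-yl (Z)-2-methylbut-2-enoate, via mixed anhydride 20 (not isolated)
Conditions: 2,4,6-trichlorobenzoyl chloride, Et3N, toluene, rt; then 18, 80 °C
Reagents that add atoms: none
Why: In this Yamaguchi-type esterification the C2 hydroxyl should attack the less hindered angeloyl carbonyl of mixed anhydride 20, and leaving out a nucleophilic acyl-transfer catalyst avoids the addition–elimination pathway that isomerises the Z (angelate) double bond to the E (tiglate) form, while no stereocentre is touched.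

## Compound list

1 | geranyl acetate, (2E)-3,7-dimethylocta-2,6-dien-1-yl acetate | CC(C)=CCC/C(C)=C/COC(C)=O | starting material
2 | (2E,6E)-8-hydroxy-3,7-dimethylocta-2,6-dien-1-yl acetate | OC/C(C)=C/CC/C(C)=C/COC(C)=O | intermediate
3 | (2E,6E)-8-chloro-3,7-dimethylocta-2,6-dien-1-yl acetate | ClC/C(C)=C/CC/C(C)=C/COC(C)=O | intermediate
4 | (2E,6E)-8-chloro-3,7-dimethylocta-2,6-dien-1-ol | ClC/C(C)=C/CC/C(C)=C/CO | intermediate
5 | (2E,6E)-8-chloro-3,7-dimethylocta-2,6-dienal (8-chlorogeranial) | ClC/C(C)=C/CC/C(C)=C/C=O | intermediate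
6 | ethyl 3-methylbut-2-enoate | CCOC(=O)C=C(C)C | starting material
7 | lithium 1-ethoxy-3-methylbuta-1,3-dien-1-olate (not isolated) | [Li]OC(OCC)=CC(C)=C | intermediate
8 | tert-butyl[(1-ethoxy-3-methylbuta-1,3-dien-1-yl)oxy]dimethylsilane | CCOC(O[Si](C)(C)C(C)(C)C)=CC(C)=C | intermediate
9 | ethyl (2E,5R,6E,10E)-12-chloro-5-hydroxy-3,7,11-trimethyldodeca-2,6,10-trienoate | CCOC(=O)/C=C(\C)C[C@@H](O)/C=C(\C)CC/C=C(\C)CCl | intermediate
10 | ethyl (2E,5R,6E,10E)-5-[(tert-butyldimethylsilyl)oxy]-12-chloro-3,7,11-trimethyldodeca-2,6,10-trienoate | CCOC(=O)/C=C(\C)C[C@@H](O[Si](C)(C)C(C)(C)C)/C=C(\C)CC/C=C(\C)CCl | intermediate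
11 | (2E,5R,6E,10E)-5-[(tert-butyldimethylsilyl)oxy]-12-chloro-3,7,11-trimethyldodeca-2,6,10-trien-1-ol | OC/C=C(\C)C[C@@H](O[Si](C)(C)C(C)(C)C)/C=C(\C)CC/C=C(\C)CCl | intermediate
12 | (2E,5R,6E,10E)-5-[(tert-butyldimethylsilyl)oxy]-12-chloro-3,7,11-trimethyldodeca-2,6,10-trienal | O=C/C=C(\C)C[C@@H](O[Si](C)(C)C(C)(C)C)/C=C(\C)CC/C=C(\C)CCl | intermediate
13 | 6-O-trimethylsilyl ether of 14 (not isolated) | CC(C)(C)[Si](C)(C)O[C@@H]1C/C(C)=C/[C@@H](O[Si](C)(C)C)[C@H](C(C)=C)CC/C(C)=C/1 | intermediate
14 | (1(10)E,4E,2R,6R,7S)-2-[(tert-butyldimethylsilyl)oxy]germacra-1(10),4,11-trien-6-ol (2β-silyloxy, 6α-hydroxy, 7β-isopropenyl) | CC(C)(C)[Si](C)(C)O[C@@H]1C/C(C)=C/[C@@H](O)[C@H](C(C)=C)CC/C(C)=C/1 | intermediate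
15 | (1(10)E,4E,2R,6S,7S)-2-[(tert-butyldimethylsilyl)oxy]germacra-1(10),4-dien-6-ol (6α-hydroxy, 7β-isopropyl) | CC(C)(C)[Si](C)(C)O[C@@H]1C/C(C)=C/[C@@H](O)[C@H](C(C)C)CC/C(C)=C/1 | intermediate
16 | (1(10)E,4E,2R,6R,7S)-2-[(tert-butyldimethylsilyl)oxy]germacra-1(10),4-dien-6-yl acetate (6β-acetoxy) | CC(C)(C)[Si](C)(C)O[C@@H]1C/C(C)=C/[C@H](OC(C)=O)[C@H](C(C)C)CC/C(C)=C/1 | intermediate
17 | (1(10)E,4E,2R,6R,7S)-2-hydroxygermacra-1(10),4-dien-6-yl acetate | O[C@@H]1C/C(C)=C/[C@H](OC(C)=O)[C@H](C(C)C)CC/C(C)=C/1 | intermediate
18 | (1S,2R,4S,5S,6R,7S,10S)-1,10:4,5-diepoxy-2-hydroxygermacran-6-yl acetate | O[C@@H]1C[C@]2(C)O[C@H]2[C@H](OC(C)=O)[C@H](C(C)C)CC[C@]2(C)O[C@@H]12 | intermediate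
19 | angelic acid, (Z)-2-methylbut-2-enoic acid | C/C=C(/C)C(=O)O | starting material
20 | (Z)-2-methylbut-2-enoic 2,4,6-trichlorobenzoic anhydride (not isolated) | C/C=C(/C)C(=O)OC(=O)c1c(Cl)cc(Cl)cc1Cl | intermediate
21 | (1S,2R,4S,5S,6R,7S,10S)-6-acetoxy-1,10:4,5-diepoxygermacran-2-yl (Z)-2-methylbut-2-enoate | C/C=C(/C)C(=O)O[C@@H]1C[C@]2(C)O[C@H]2[C@H](OC(C)=O)[C@H](C(C)C)CC[C@]2(C)O[C@@H]12 | target

## Step count and risks

Total step count: 15. Longest linear sequence: 14 steps (steps 1–4 and 6–15, from geranyl acetate 1); step 5 is a one-step side branch.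

Steps most likely to fail: 10, 12 and 15.

**Step 10.** The ligand may not override the small intrinsic bias of the chain, so that the allyl group adds to both faces of the aldehyde and two 6,7-trans diastereomers form; chain-to-chain coupling may also outrun closure of the strained ten-membered ring.

**Step 12.** The SN2 displacement at the branched allylic carbinol may be slow, so that elimination or ionisation of the oxyphosphonium ion, followed by allylic transposition or transannular capture by the C1=C10 alkene, takes over. The fallback resets C6 by oxidation and reduction. It sets out from 15, which is oxidised with Dess–Martin periodinane and NaHCO3 to the enone F1. 1,2-Reduction with LiBH(sBu)3 in THF at −78 °C should deliver hydride from the face opposite the C7 isopropyl group and give the 6β-alcohol F2. Acetylation (Ac2O, DMAP, pyridine) brings the fallback back to the route at 16.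

**Step 15.** The angeloyl group may isomerise from Z to E (tiglate formation) during the slow, heated acylation of the hindered C2 hydroxyl. The fallback builds the Z-alkene on the substrate. It sets out from 18, which is esterified with 2-[bis(2,2,2-trifluoroethoxy)phosphoryl]propanoic acid (dicyclohexylcarbodiimide, DMAP, CH2Cl2, 0 °C) to the phosphonate ester F3. A Still–Gennari olefination with acetaldehyde (KN(SiMe3)2, 18-crown-6, THF, −78 °C) should then form the Z-2-methylbut-2-enoate directly, and the fallback comes back to the route at 21.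

## Further compounds

F1 | step 12 | (1(10)E,4E,2R,7S)-2-[(tert-butyldimethylsilyl)oxy]germacra-1(10),4-dien-6-one | CC(C)(C)[Si](C)(C)O[C@@H]1C/C(C)=C/C(=O)[C@H](C(C)C)CC/C(C)=C/1
F2 | step 12 | (1(10)E,4E,2R,6R,7S)-2-[(tert-butyldimethylsilyl)oxy]germacra-1(10),4-dien-6-ol (6β-hydroxy) | CC(C)(C)[Si](C)(C)O[C@@H]1C/C(C)=C/[C@H](O)[C@H](C(C)C)CC/C(C)=C/1
F3 | step 15 | 2-[bis(2,2,2-trifluoroethoxy)phosphoryl]propanoate of 18 (both epimers at the phosphonate carbon) | CC(C(=O)O[C@@H]1C[C@]2(C)O[C@H]2[C@H](OC(C)=O)[C@H](C(C)C)CC[C@]2(C)O[C@@H]12)P(=O)(OCC(F)(F)F)OCC(F)(F)F
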